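**Retrosynthetic overview**
- Target ⇐ unmasking of the α-methylene ester (amine N-oxide, Cope elimination), desilylation and site-selective C8–O acetylation of a masked tetraol.
- C4–O bond ⇐ α-face Markovnikov hydration (oxymercuration) of a 4(15)-alkene in the saturated trans-decalin.
- C6–O and C8–O bonds (with H5 and H7) ⇐ one-flask all-α dihydroboration–oxidation of a 5,7-diene (key step, proposed new); a C15 selenide eliminates to the 4(15)-alkene in the same work-up.
- 5,7-Diene ⇐ dienyl triflate + zinc enolate of methyl 3-(dimethylamino)propanoate (C7–C11 bond; amine = masked acrylate).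
- Dienyl triflate ⇐ (R)-Wieland–Miescher ketone by γ-methylenation, PhSeH 1,6-addition and C1 reduction; no ring is formed, ring A and ring B arrive fused in the starting decalin.

Assumption: eudesmane numbering is used (decalin C1–C10, C14 = angular methyl on C10, C15 = carbon on C4, C11–C13 = side chain on C7; α = face opposite C14); the C4 centre of the selenide intermediates is drawn as its pseudo-equatorial 4α epimer and C11 of the amino-ester intermediates is left undefined (epimer mixture), both centres being erased later.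

Step 1
Reactants: 1 (R)-Wieland–Miescher ketone
Product: 2 (8aR)-8a-methyl-4-methylidene-2,3,4,7,8,8a-hexahydronaphthalene-1,6-dione (4-methylene dienedione)
Conditions: CH2(OEt)2, POCl3, NaOAc, CHCl3, reflux
Reagents that add atoms: diethoxymethane, CCOCOCC
Why: Vinylogous alkoxymethylation–elimination of the enone through its dienol (Mannich/Prins-type γ-methylenation, the standard 6-methylenation of 4-en-3-ones): the ethoxymethyl cation attacks C4 and ethanol is lost to give the linear dienone, while the saturated C1 ketone is untouched and no stereocentre is created.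

Step 2
Reactants: 2 4-methylene dienedione
Product: 3 (4R,8aR)-8a-methyl-4-[(phenylselanyl)methyl]-3,4,8,8a-tetrahydronaphthalene-1,6(2H,7H)-dione
Conditions: PhSeH (1.1 equiv), Et3N (10 mol%), CH2Cl2, 0 °C → rt
Reagents that add atoms: benzeneselenol, [SeH]c1ccccc1
Why: 1,6-Conjugate (seleno-Michael) addition of the soft selenol to the unhindered terminal CH2 of the linear dienone, with amine-mediated equilibration back to the conjugated enone and the CH2SePh group pseudo-equatorial (4α); this centre only masks the 4(15)-alkene and is erased in step 6.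

Step 3
Reactants: 3 selenide enedione
Product: 4 (4aR,5R,8R)-5-hydroxy-4a-methyl-8-[(phenylselanyl)methyl]-4,4a,5,6,7,8-hexahydronaphthalen-2(3H)-one (1β-hydroxy enone)
Conditions: NaBH4 (0.3 equiv), EtOH, −20 °C
Reagents that add atoms: none
Why: Chemoselective borohydride reduction of the saturated ketone in the presence of the less electrophilic enone (as for the parent diketone); hydride attacks C1 from the α-face, anti to the neighbouring angular methyl, giving the equatorial 1β-alcohol (1R).

Step 4
Reactants: 4 1β-hydroxy enone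
Product: 6 1β-(triethylsilyloxy)-15-(phenylselanyl)-11,12,13-trinoreudesma-5,7-dien-7-yl trifluoromethanesulfonate (dienyl triflate), via triethylsilyl ether 5 (not isolated)
Conditions: TESOTf (1.05 equiv), 2,6-lutidine, THF, −78 °C; then KN(SiMe3)2 (2.3 equiv), −78 °C; then PhNTf2, −78 → 0 °C
Reagents that add atoms: triethylsilyl trifluoromethanesulfonate, CC[Si](CC)(CC)OS(=O)(=O)C(F)(F)F; N-phenylbis(trifluoromethanesulfonimide), O=S(=O)(N(c1ccccc1)S(=O)(=O)C(F)(F)F)C(F)(F)F
Why: O-silylation followed by kinetic enol triflate formation: the hindered amide base removes an α′-proton at C8 at −78 °C to give the cross-conjugated dienolate, which is O-sulfonylated; the low temperature avoids γ-deprotonation at C4 (which would expel selenolate), and no stereocentre is formed.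

Step 5
Reactants: 6 dienyl triflate; 7 methyl 3-(dimethylamino)propanoate
Product: 9 methyl 13-(dimethylamino)-15-(phenylselanyl)-1β-(triethylsilyloxy)eudesma-5,7-dien-12-oate, via chlorozinc enolate 8 (not isolated)
Conditions: 7, LiN(SiMe3)2, THF, −78 °C; ZnCl2, → rt; then 6, Pd(dba)2 (5 mol%), P(t-Bu)3 (10 mol%), THF, 45 °C
Reagents that add atoms: none
Why: Negishi-type cross-coupling of an ester zinc enolate with an alkenyl triflate (oxidative addition to zerovalent palladium, transmetalation, reductive elimination) forms the C7–C11 bond; the β-amino group is too poor a leaving group to be lost from the enolate and serves as the masked α-methylene, and C11 forms as an inconsequential epimer mixture.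

Step 6
Reactants: 9 dienyl amino ester
Product: 12 methyl 13-(dimethylamino)-6α,8α-dihydroxy-1β-(triethylsilyloxy)-5αH,7αH-eudesm-4(15)-en-12-oate, via bis-borane adduct 10 (not isolated), via selenoxide 11 (not isolated)
Conditions: BF3·OEt2 (1.1 equiv), THF, 0 °C; BH3·THF (5 equiv), 0 °C → rt; then 1 M aq NaOH, 30% H2O2, 0 °C → rt
Reagents that add atoms: hydrogen peroxide, OO
Why: Proposed new method: one-flask exhaustive all-syn dihydroboration of a ring-fused, 2-substituted homoannular 1,3-diene followed by a single alkaline-peroxide work-up that also triggers a selenoxide elimination; with the amine held as its BF3 adduct, electrophilic BH3 adds first to the less hindered 7,8-bond (boron on the terminal CH, C8) and then to the 5,6-bond (boron on C6), each on the α-face because the β-face is covered by the axial angular methyl, and the excess of borane keeps the second addition intermolecular so that no 5,8-bridged borane forms; stereoretentive C–B oxidation therefore delivers the 6α- and 8α-C–O bonds together with 5α-H and 7α-H (the four ring-B centres as in the target), while the same oxidant converts the selenide into selenoxide 11, which undergoes syn-elimination through its only β-hydrogen (C4–H) to give the 4(15)-alkene; the closest known reactions are the hydroboration–oxidation of steroidal 5,7-dienes, which stops at the 6α-hydroxy-7-ene because C8 is fully substituted there, and the dihydroboration of cyclohexa-1,3-diene to 1,3-diols.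

Step 7
Reactants: 12 amino diol with 4(15)-alkene
Product: 14 methyl 13-(dimethylamino)-4α,6α,8α-trihydroxy-1β-(triethylsilyloxy)eudesman-12-oate, via organomercurial 13 (not isolated)
Conditions: Hg(OAc)2 (1.5 equiv), THF/H2O (1:1), rt; then NaBH4, 1 M aq NaOH, 0 °C
Reagents that add atoms: water, O
Why: Markovnikov oxymercuration–demercuration: water opens the mercurinium ion at the tertiary C4 from the equatorial α-face because the axial β-face is shielded by the syn-axial angular methyl (the sense seen with 4(15)-eudesmenes), giving the 4α-hydroxy-4β-methyl centre (4R); the brief cold borohydride demercuration leaves ester, silyl ether and amine intact.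

Step 8
Reactants: 14 amino triol
Product: 15 methyl 8α-acetoxy-13-(dimethylamino)-4α,6α-dihydroxy-1β-(triethylsilyloxy)eudesman-12-oate
Conditions: Ac2O (1.2 equiv), pyridine, DMAP (5 mol%), CH2Cl2, −20 °C
Reagents that add atoms: acetic anhydride, CC(=O)OC(C)=O
Why: Nucleophile-catalysed (DMAP) acyl transfer is site-selective for the 8α-hydroxyl, the only unhindered secondary alcohol: O1 is silylated, the C4 alcohol is tertiary, and the 6α-hydroxyl is flanked by C5 and C7 and hydrogen-bonded to the peri 4α-hydroxyl; no stereocentre changes.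

Step 9
Reactants: 15 amino acetate
Product: 18 methyl (1R,4R,5S,6S,7S,8S,10R)-8-acetoxy-1,4,6-trihydroxyeudesm-11(13)-en-12-oate (target), via amine N-oxide 16 (not isolated), via silyl-protected acrylate 17 (not isolated)
Conditions: mCPBA (1.05 equiv), CH2Cl2, −20 °C → rt; then HF·pyridine, THF/pyridine, 0 °C → rt
Reagents that add atoms: none
Why: Amine N-oxidation then Cope elimination (syn, through C11–H, the only β-hydrogen and activated by the ester) unveils the 11(13)-methylene ester at room temperature and erases C11, after which fluoride-mediated desilylation frees the 1β-hydroxyl without touching acetate or acrylate.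

**Compound list**
1 | (R)-(−)-Wieland–Miescher ketone, (8aR)-8a-methyl-3,4,8,8a-tetrahydronaphthalene-1,6(2H,7H)-dione | O=C1C=C2[C@@](C)(CC1)C(=O)CCC2 | starting material
2 | (8aR)-8a-methyl-4-methylidene-2,3,4,7,8,8a-hexahydronaphthalene-1,6-dione | O=C1C=C2[C@@](C)(CC1)C(=O)CCC2=C | intermediate
3 | (4R,8aR)-8a-methyl-4-[(phenylselanyl)methyl]-3,4,8,8a-tetrahydronaphthalene-1,6(2H,7H)-dione (4α-CH2SePh) | O=C1C=C2[C@@](C)(CC1)C(=O)CC[C@H]2C[Se]c3ccccc3 | intermediate
4 | (4aR,5R,8R)-5-hydroxy-4a-methyl-8-[(phenylselanyl)methyl]-4,4a,5,6,7,8-hexahydronaphthalen-2(3H)-one (1β-OH) | O=C1C=C2[C@@](C)(CC1)[C@H](O)CC[C@H]2C[Se]c3ccccc3 | intermediate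
5 | 1-O-triethylsilyl ether of 4 (formed in the flask in step 4) | O=C1C=C2[C@@](C)(CC1)[C@H](O[Si](CC)(CC)CC)CC[C@H]2C[Se]c3ccccc3 | intermediate
6 | 1β-(triethylsilyloxy)-15-(phenylselanyl)-11,12,13-trinoreudesma-5,7-dien-7-yl trifluoromethanesulfonate (4βH) | FC(F)(F)S(=O)(=O)OC=1C=C2[C@@](C)(CC1)[C@H](O[Si](CC)(CC)CC)CC[C@H]2C[Se]c3ccccc3 | intermediate
7 | methyl 3-(dimethylamino)propanoate | COC(=O)CCN(C)C | starting material
8 | chlorozinc enolate of 7, methyl 2-(chlorozincio)-3-(dimethylamino)propanoate (formed in the flask in step 5) | COC(=O)C([Zn]Cl)CN(C)C | intermediate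
9 | methyl 13-(dimethylamino)-15-(phenylselanyl)-1β-(triethylsilyloxy)eudesma-5,7-dien-12-oate (4βH; C11 epimers) | COC(=O)C(CN(C)C)C=1C=C2[C@@](C)(CC1)[C@H](O[Si](CC)(CC)CC)CC[C@H]2C[Se]c3ccccc3 | intermediate
10 | 6α,8α-bis(boranyl) adduct of 9 (5αH, 7αH; amine as its BF3 adduct; formed in the flask in step 6) | COC(=O)C(C[N+](C)(C)[B-](F)(F)F)[C@H]1[C@H]([BH2])[C@@H]2[C@@](C)(C[C@@H]1[BH2])[C@H](O[Si](CC)(CC)CC)CC[C@H]2C[Se]c3ccccc3 | intermediate
11 | methyl 13-(dimethylamino)-6α,8α-dihydroxy-15-(phenylseleninyl)-1β-(triethylsilyloxy)-5αH,7αH-eudesman-12-oate (selenoxide; formed in the flask in step 6) | COC(=O)C(CN(C)C)[C@H]1[C@H](O)[C@@H]2[C@@](C)(C[C@@H]1O)[C@H](O[Si](CC)(CC)CC)CC[C@H]2C[Se](=O)c3ccccc3 | intermediate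
12 | methyl 13-(dimethylamino)-6α,8α-dihydroxy-1β-(triethylsilyloxy)-5αH,7αH-eudesm-4(15)-en-12-oate | COC(=O)C(CN(C)C)[C@H]1[C@H](O)[C@@H]2[C@@](C)(C[C@@H]1O)[C@H](O[Si](CC)(CC)CC)CCC2=C | intermediate
13 | 15-(acetoxymercurio)-4α-hydroxy adduct of 12 (formed in the flask in step 7) | COC(=O)C(CN(C)C)[C@H]1[C@H](O)[C@@H]2[C@@](C)(C[C@@H]1O)[C@H](O[Si](CC)(CC)CC)CC[C@@]2(C[Hg]OC(C)=O)O | intermediate
14 | methyl 13-(dimethylamino)-4α,6α,8α-trihydroxy-1β-(triethylsilyloxy)eudesman-12-oate | COC(=O)C(CN(C)C)[C@H]1[C@H](O)[C@@H]2[C@@](C)(C[C@@H]1O)[C@H](O[Si](CC)(CC)CC)CC[C@@]2(C)O | intermediate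
15 | methyl 8α-acetoxy-13-(dimethylamino)-4α,6α-dihydroxy-1β-(triethylsilyloxy)eudesman-12-oate | COC(=O)C(CN(C)C)[C@H]1[C@H](O)[C@@H]2[C@@](C)(C[C@@H]1OC(C)=O)[C@H](O[Si](CC)(CC)CC)CC[C@@]2(C)O | intermediate
16 | N-oxide of 15 (formed in the flask in step 9) | COC(=O)C(C[N+](C)(C)[O-])[C@H]1[C@H](O)[C@@H]2[C@@](C)(C[C@@H]1OC(C)=O)[C@H](O[Si](CC)(CC)CC)CC[C@@]2(C)O | intermediate
17 | methyl 8α-acetoxy-4α,6α-dihydroxy-1β-(triethylsilyloxy)eudesm-11(13)-en-12-oate (formed in the flask in step 9) | C=C(C(=O)OC)[C@H]1[C@H](O)[C@@H]2[C@@](C)(C[C@@H]1OC(C)=O)[C@H](O[Si](CC)(CC)CC)CC[C@@]2(C)O | intermediate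
18 | methyl (1R,4R,5S,6S,7S,8S,10R)-8-acetoxy-1,4,6-trihydroxyeudesm-11(13)-en-12-oate (8α-OAc; 1β,4α,6α-OH; 5αH,7αH) | C=C(C(=O)OC)[C@H]1[C@H](O)[C@@H]2[C@@](C)(C[C@@H]1OC(C)=O)[C@H](O)CC[C@@]2(C)O | target

**Step count and risks**
Total steps: 9. Longest linear sequence: 9 steps (1 → 18).

Step 5 (enolate cross-coupling; a β-amino ester enolate, a hindered dienyl triflate and a selenide in the same flask). The fallback sets out from 6 and comes back at 9. Stille coupling of 6 with methyl 2-(tributylstannyl)acrylate (Pd(PPh3)4, CuI, DMF, rt) gives methyl 15-(phenylselanyl)-1β-(triethylsilyloxy)eudesma-5,7,11(13)-trien-12-oate F1. Conjugate addition of dimethylamine to its acrylate (THF/MeOH, 0 °C, protonation at C11) then returns 9.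

Step 6 (the proposed new step; risks are incomplete second addition, 1,4-diol formation through allylic boranes, and loss of face control). The fallback uses known chemistry only, sets out from 9 and comes back at 11, which goes on to 12 in the same flask. It replaces the exhaustive addition by two separately precedented mono-hydroborations with isolation in between.
- 9-BBN (1.2 equiv, THF, 0 °C → rt) adds only to the less hindered 7,8-bond, giving the C8 B-alkyl-9-borabicyclo[3.3.1]nonane adduct F2.
- Me3NO (THF, 60 °C), which leaves the selenide alone, oxidises it to the homoallylic alcohol methyl 13-(dimethylamino)-8α-hydroxy-15-(phenylselanyl)-1β-(triethylsilyloxy)eudesm-5-en-12-oate F3.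
- The isolated 5,6-bond of F3 is hydroborated as in 5-ene steroids (BF3·OEt2; BH3·SMe2, THF) to the 6α-boranyl adduct F4 (5αH).
- Alkaline H2O2 converts F4 into 11.

Step 8 (site-selective acetylation; risk of 6-O-acetyl and diacetyl by-products). The fallback sets out from 14 and comes back at 15. Phenylboronic acid (toluene, 4 Å sieves, rt) ties up the peri 4α,6α-diol as the six-membered cyclic 4,6-O-phenylboronate of 14 F5. The only remaining hydroxyl is acetylated (Ac2O, pyridine, DMAP, rt) to the 8-O-acetyl boronate F6. Transesterification with pinacol (THF, rt) releases 15.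

Further compounds
F1 | step 5 | methyl 15-(phenylselanyl)-1β-(triethylsilyloxy)eudesma-5,7,11(13)-trien-12-oate (4βH) | C=C(C(=O)OC)C=1C=C2[C@@](C)(CC1)[C@H](O[Si](CC)(CC)CC)CC[C@H]2C[Se]c3ccccc3
F2 | step 6 | C8 B-alkyl-9-borabicyclo[3.3.1]nonane adduct of 9 (8α-boryl, 7αH, 5-ene) | COC(=O)C(CN(C)C)[C@H]1C=C2[C@@](C)(C[C@@H]1B3C4CCCC3CCC4)[C@H](O[Si](CC)(CC)CC)CC[C@H]2C[Se]c5ccccc5
F3 | step 6 | methyl 13-(dimethylamino)-8α-hydroxy-15-(phenylselanyl)-1β-(triethylsilyloxy)-7αH-eudesm-5-en-12-oate | COC(=O)C(CN(C)C)[C@H]1C=C2[C@@](C)(C[C@@H]1O)[C@H](O[Si](CC)(CC)CC)CC[C@H]2C[Se]c3ccccc3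
F4 | step 6 | 6α-boranyl adduct of F3 (5αH; amine as its BF3 adduct, O8 as its boryl ether) | COC(=O)C(C[N+](C)(C)[B-](F)(F)F)[C@H]1[C@H]([BH2])[C@@H]2[C@@](C)(C[C@@H]1O[BH2])[C@H](O[Si](CC)(CC)CC)CC[C@H]2C[Se]c3ccccc3
F5 | step 8 | cyclic 4,6-O-phenylboronate of 14 | COC(=O)C(CN(C)C)[C@H]1[C@H](O3)[C@@H]2[C@@](C)(C[C@@H]1O)[C@H](O[Si](CC)(CC)CC)CC[C@@]2(C)OB3c4ccccc4
F6 | step 8 | 8-O-acetate of F5 | COC(=O)C(CN(C)C)[C@H]1[C@H](O3)[C@@H]2[C@@](C)(C[C@@H]1OC(C)=O)[C@H](O[Si](CC)(CC)CC)CC[C@@]2(C)OB3c4ccccc4
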